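**Strategy.** Everything rests on opening ring B (C5–C10, labdane numbering) at C5–C10 and C8–C9, an intramolecular Diels–Alder retron: the C6 oxygen marks a 2-silyloxydiene C5=C6(OTBS)–C7=C8 and C9=C10 an (E)-β-methyl enoate, linked through C1–C4. Heating the open-chain triene closes rings A and B at once and sets C5, C9 and the quaternary C10 under control of the one stereocentre present, quaternary C4, which is made by Sharpless epoxidation and a stereospecific epoxy silyl ether rearrangement. The resulting C6 enol ether is then turned into the 6,8-dioxygenation (enone, epoxide, reductive opening); the diene side chain is attached last.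

Key step: step 10

Remark: atoms carry labdane numbers throughout (ring A = C1–C5 and C10; ring B = C5–C10; C18 and C19 on C4, C20 on C10, C17 on C8, side chain C11–C16 on C9). In the target the methyl groups on C4, C8 and C10 and the C9 side chain lie on one face; H5, H9, the 8-OH, the 6-OAc and the CH2OH on C4 lie on the other; the rings are trans-fused.
Assumption: 2-chloro-1,3-butadiene is bought as its stabilised solution.

Step 1
Reactants: 1 pent-1-en-4-yne
Product: 4 (2E)-3-methylhexa-2,5-dien-1-ol, via alkenylalane 2 (not isolated), via alanate 3 (not isolated)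
Conditions: AlMe3 (2.2 equiv), Cp2ZrCl2 (20 mol %), CH2Cl2, 0 → 23 °C; then n-BuLi, THF, −78 °C; (CH2O)n, −78 → 23 °C
Reagents that add atoms: trimethylaluminium, C[Al](C)C; paraformaldehyde (as formaldehyde), C=O
Why: Negishi carboalumination (zirconium-catalysed syn addition of methyl–aluminium to the terminal alkyne, methyl to the internal carbon) and hydroxymethylation of the derived alanate with retention should give the (E)-trisubstituted allylic alcohol, the isolated alkene being inert.

Step 2
Reactants: 5 methyl acetoacetate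
Product: 6 methyl (2E)-3-{[(trifluoromethyl)sulfonyl]oxy}but-2-enoate
Conditions: Tf2O, aq. Me4NOH, hexane/toluene, 5 °C
Reagents that add atoms: trifluoromethanesulfonic anhydride, O=S(=O)(OS(=O)(=O)C(F)(F)F)C(F)(F)F
Why: O-triflation of the acetoacetate enolate with a non-chelating ammonium counter-ion should favour the (E)-enol triflate, which places the leaving group trans to the ester.

Step 3
Reactants: 4 (2E)-3-methylhexa-2,5-dien-1-ol; 6 methyl (2E)-3-{[(trifluoromethyl)sulfonyl]oxy}but-2-enoate
Product: 8 methyl (2E,7E)-9-hydroxy-3,7-dimethylnona-2,7-dienoate, via alkylborane 7 (not isolated)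
Conditions: 9-BBN (2.2 equiv, one equivalent is taken up by the OH), THF, 0 → 23 °C; then 6, Pd(dppf)Cl2 (5 mol %), 3 M aq. K3PO4, DMF, 23 °C
Reagents that add atoms: none
Why: 9-BBN hydroborates only the monosubstituted alkene (boron at the terminal carbon, C1) and the B-alkyl Suzuki–Miyaura coupling with 6 proceeds with retention, so the (E)-enoate C9=C10 is formed with C1 trans to the ester.

Step 4
Reactants: 8 methyl (2E,7E)-9-hydroxy-3,7-dimethylnona-2,7-dienoate
Product: 9 methyl (2E)-6-[(2R,3R)-3-(hydroxymethyl)-2-methyloxiran-2-yl]-3-methylhex-2-enoate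
Conditions: Ti(OiPr)4 (10 mol %), D-(−)-diisopropyl tartrate (12 mol %), t-BuOOH (2 equiv), 4 Å MS, CH2Cl2, −20 °C
Reagents that add atoms: tert-butyl hydroperoxide, CC(C)(C)OO
Why: Sharpless asymmetric epoxidation: with the D-(−)-tartrate ligand an (E)-3,3-disubstituted allylic alcohol of this type should give the (2R,3R)-epoxy alcohol, and the enoate alkene, which is no allylic alcohol, should not react.

Step 5
Reactants: 9 methyl (2E)-6-[(2R,3R)-3-(hydroxymethyl)-2-methyloxiran-2-yl]-3-methylhex-2-enoate
Product: 10 methyl (2E)-6-[(2R,3R)-3-{[(tert-butyldimethylsilyl)oxy]methyl}-2-methyloxiran-2-yl]-3-methylhex-2-enoate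
Conditions: TBSCl, imidazole, DMF, 0 → 23 °C
Reagents that add atoms: tert-butyldimethylsilyl chloride, CC(C)(C)[Si](C)(C)Cl
Why: Standard silylation of the primary alcohol; the silyl ether is the migrating-group carrier of the next step and the C18 protecting group to the end.

Step 6
Reactants: 10 methyl (2E)-6-[(2R,3R)-3-{[(tert-butyldimethylsilyl)oxy]methyl}-2-methyloxiran-2-yl]-3-methylhex-2-enoate
Product: 11 methyl (2E,7R)-8-[(tert-butyldimethylsilyl)oxy]-7-formyl-3,7-dimethyloct-2-enoate
Conditions: MeAl(OAr)2 (Ar = 4-bromo-2,6-di-tert-butylphenyl, 3 equiv, from AlMe3 and ArOH), CH2Cl2, −78 °C; aq. NaF work-up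
Reagents that add atoms: none
Why: Organoaluminium-promoted rearrangement of an epoxy silyl ether (semipinacol type): the bulky Lewis acid ionises the tertiary C–O bond and the siloxymethyl group migrates anti to it, so the epoxide chirality is passed with inversion to the new quaternary centre C4 (R), which now carries CHO (C5), CH2OTBS (C18), CH3 and the chain.

Step 7
Reactants: 11 methyl (2E,7R)-8-[(tert-butyldimethylsilyl)oxy]-7-formyl-3,7-dimethyloct-2-enoate
Product: 12 methyl (2E,7S)-7-{[(tert-butyldimethylsilyl)oxy]methyl}-3,7-dimethylnon-2-en-8-ynoate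
Conditions: dimethyl (1-diazo-2-oxopropyl)phosphonate, K2CO3, MeOH, 0 → 23 °C
Reagents that add atoms: dimethyl (1-diazo-2-oxopropyl)phosphonate, CC(=O)C(=[N+]=[N-])P(=O)(OC)OC
Why: Ohira–Bestmann (Seyferth–Gilbert) homologation; the aldehyde has no α-hydrogen, so neither epimerisation nor β-elimination of the silyloxy group can occur.

Step 8
Reactants: 12 methyl (2E,7S)-7-{[(tert-butyldimethylsilyl)oxy]methyl}-3,7-dimethylnon-2-en-8-ynoate; 13 (E)-1-bromoprop-1-ene
Product: 14 methyl (2E,7S,10E)-7-{[(tert-butyldimethylsilyl)oxy]methyl}-3,7-dimethyldodeca-2,10-dien-8-ynoate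
Conditions: PdCl2(PPh3)2 (3 mol %), CuI (6 mol %), Et3N, THF, 23 °C
Reagents that add atoms: none
Why: Sonogashira coupling, which keeps the (E)-geometry of the vinyl bromide and brings in C7, C8 and C17.

Step 9
Reactants: 14 methyl (2E,7S,10E)-7-{[(tert-butyldimethylsilyl)oxy]methyl}-3,7-dimethyldodeca-2,10-dien-8-ynoate
Product: 15 methyl (2E,7S,10E)-7-{[(tert-butyldimethylsilyl)oxy]methyl}-3,7-dimethyl-9-oxododeca-2,10-dienoate
Conditions: (IPr)AuCl (2 mol %), AgSbF6 (2 mol %), H2O, 1,4-dioxane, 60 °C (IPr = 1,3-bis(2,6-diisopropylphenyl)imidazol-2-ylidene)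
Reagents that add atoms: water, O
Why: Gold-catalysed alkyne hydration: water should attack C6, the alkyne carbon that is conjugated to the alkene and remote from the quaternary centre, giving the (E)-enone with C5 as CH2.

Step 10
Reactants: 15 methyl (2E,7S,10E)-7-{[(tert-butyldimethylsilyl)oxy]methyl}-3,7-dimethyl-9-oxododeca-2,10-dienoate
Product: 17 methyl 6,18-bis[(tert-butyldimethylsilyl)oxy]-12,13,14,15,16-pentanorlabd-6-en-11-oate (trans-fused; C4, C5, C9, C10 as in the target; 8-methyl cis to 10-methyl), via silyl dienol ether 16 (not isolated)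
Conditions: TBSOTf (1.3 equiv), Et3N (2.5 equiv), toluene, −20 → 23 °C; filtered under argon; then toluene (0.01 M), BHT (5 mol %), 170 °C, sealed tube
Reagents that add atoms: tert-butyldimethylsilyl trifluoromethanesulfonate, CC(C)(C)[Si](C)(C)OS(=O)(=O)C(F)(F)F
Why: Soft enolisation should give the (Z)-2-silyloxydiene 16 (C4 and OTBS cis on C5=C6), which on heating undergoes a concerted, asynchronous type 1 intramolecular Diels–Alder reaction of a 1,3,9-decatriene; the closest known reaction type is the thermal cycloaddition of a 2-silyloxydiene onto a tethered β-methyl enoate that creates an angular methyl group. Ring A is closed by the C5–C10 bond through a chair-like arrangement of the C1–C4 tether and ring B by the [4+2] union itself, C5–C10 and C8–C9 forming suprafacially on both partners. C9 and C10 follow from the (E)-enoate (C11 cis to the 10-methyl); C5 follows from the diene geometry with the ester endo (trans fusion), and any cis-fused epimer converges at step 14, where C5 is α to the ketone; C8 follows from the (E)-propenyl terminus and is erased at step 13. The step needs π-facial selectivity with respect to quaternary C4: the C4 substituent that lies near the diene plane feels A(1,3) strain with the cis OTBS group and a developing 1,3-diaxial contact with the 10-methyl, so the small methyl should take that pseudo-axial site and CH2OTBS the pseudo-equatorial one, which puts the C4 methyl cis to the 10-methyl as required. Periselectivity is secured by the tether length, which allows only the 6,6-fused mode.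

Step 11
Reactants: 17 methyl 6,18-bis[(tert-butyldimethylsilyl)oxy]-12,13,14,15,16-pentanorlabd-6-en-11-oate
Product: 18 6,18-bis[(tert-butyldimethylsilyl)oxy]-12,13,14,15,16-pentanorlabd-6-en-11-al
Conditions: i-Bu2AlH (1.15 equiv), CH2Cl2, −78 °C; MeOH, then aq. Rochelle salt
Reagents that add atoms: none
Why: Reduction of the hindered ester with DIBAL-H should stop at the aluminium hemiacetal at −78 °C and give the aldehyde, while the silyl enol ether masks the C6 ketone.

Step 12
Reactants: 18 6,18-bis[(tert-butyldimethylsilyl)oxy]-12,13,14,15,16-pentanorlabd-6-en-11-al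
Product: 19 6,18-bis[(tert-butyldimethylsilyl)oxy]-13,14,15,16-tetranorlabda-6,11-diene
Conditions: Ph3PCH3Br, KOtBu, THF, 0 → 23 °C
Reagents that add atoms: methyltriphenylphosphonium bromide, C[P+](c1ccccc1)(c1ccccc1)c1ccccc1.[Br-]
Why: Wittig methylenation brings in C12; the equatorial C9 substituent is the stable epimer, so base contact does not change C9.

Step 13
Reactants: 19 6,18-bis[(tert-butyldimethylsilyl)oxy]-13,14,15,16-tetranorlabda-6,11-diene
Product: 20 18-[(tert-butyldimethylsilyl)oxy]-13,14,15,16-tetranorlabda-7,11-dien-6-one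
Conditions: Pd(OAc)2 (1.1 equiv), MeCN, 23 → 40 °C
Reagents that add atoms: none
Why: Saegusa–Ito oxidation: the palladium enolate formed at C7 can only lose the hydrogen on C8, which gives the C7=C8 enone regiospecifically and removes the C8 stereocentre.

Step 14
Reactants: 20 18-[(tert-butyldimethylsilyl)oxy]-13,14,15,16-tetranorlabda-7,11-dien-6-one
Product: 21 7,8-epoxy-18-[(tert-butyldimethylsilyl)oxy]-13,14,15,16-tetranorlabd-11-en-6-one (epoxide oxygen on the face opposite the 10-methyl)
Conditions: 30% aq. H2O2, NaOH (0.3 equiv), MeOH/THF, 0 → 23 °C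
Reagents that add atoms: hydrogen peroxide, OO
Why: Weitz–Scheffer epoxidation: hydroperoxide should add to C8 on the face opposite the axial 10-methyl and close onto C7, which sets the C8–O bond anti to C20 with the 8-methyl cis to it, and the base equilibrates C5 to the trans ring fusion.

Step 15
Reactants: 21 7,8-epoxy-18-[(tert-butyldimethylsilyl)oxy]-13,14,15,16-tetranorlabd-11-en-6-one
Product: 23 18-[(tert-butyldimethylsilyl)oxy]-13,14,15,16-tetranorlabd-11-ene-6,8-diol (C4, C5, C6, C8, C9, C10 as in the target), via hydroxy ketone 22 (not isolated)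
Conditions: Li (8 equiv), NH3(l)/THF, −78 °C, short contact; then MeOH, −78 → −45 °C; NH4Cl
Reagents that add atoms: none
Why: Dissolving-metal reduction: the ketyl expels the α-oxygen (C7–O) to give, after protonation, hydroxy ketone 22, and the ketone is then reduced under thermodynamic control to the equatorial 6-alcohol, because the axial epimer would be 1,3-diaxial to the methyl groups on C4 and C10.

Step 16
Reactants: 23 18-[(tert-butyldimethylsilyl)oxy]-13,14,15,16-tetranorlabd-11-ene-6,8-diol; 24 2-chloro-1,3-butadiene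
Product: 26 18-[(tert-butyldimethylsilyl)oxy]labda-13(16),14-diene-6,8-diol, via alkylborane 25 (not isolated)
Conditions: 9-BBN (4 equiv, two are taken up by the OH groups), THF, 23 → 50 °C; then 24, Pd(OAc)2 (5 mol %), SPhos (10 mol %), 3 M aq. K3PO4, THF, 40 °C
Reagents that add atoms: none
Why: 9-BBN adds to the vinyl group with boron at C12, and a B-alkyl Suzuki–Miyaura coupling with the vinyl chloride (electron-rich biarylphosphine ligand) forms C12–C13 and so the 2-substituted butadiene.

Step 17
Reactants: 26 18-[(tert-butyldimethylsilyl)oxy]labda-13(16),14-diene-6,8-diol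
Product: 27 18-[(tert-butyldimethylsilyl)oxy]-8-hydroxylabda-13(16),14-dien-6-yl acetate
Conditions: Ac2O, DMAP (0.2 equiv), pyridine, CH2Cl2, 23 °C
Reagents that add atoms: acetic anhydride, CC(=O)OC(C)=O
Why: DMAP-catalysed acylation should reach only the secondary equatorial 6-OH, since the tertiary 8-OH does not react and O18 is silylated.

Step 18
Reactants: 27 18-[(tert-butyldimethylsilyl)oxy]-8-hydroxylabda-13(16),14-dien-6-yl acetate
Product: 28 (4S,5S,6R,8S,9S,10R)-8,18-dihydroxylabda-13(16),14-dien-6-yl acetate (target)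
Conditions: HF·pyridine, pyridine, THF, 0 → 23 °C
Reagents that add atoms: none
Why: Fluoride cleaves the primary silyl ether under buffered, weakly acidic conditions that should leave the acetate (no shift from O6 to O18), the tertiary alcohol and the diene untouched.

**Compound list**

1 | pent-1-en-4-yne | C=CCC#C | starting material
2 | dimethyl[(1E)-2-methylpenta-1,4-dien-1-yl]alane | C=CC/C(C)=C/[Al](C)C | intermediate
3 | lithium butyldimethyl[(1E)-2-methylpenta-1,4-dien-1-yl]alanate | [Li+].C=CC/C(C)=C/[Al-](C)(C)CCCC | intermediate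
4 | (2E)-3-methylhexa-2,5-dien-1-ol | C=CC/C(C)=C/CO | intermediate
5 | methyl acetoacetate | COC(=O)CC(C)=O | starting material
6 | methyl (2E)-3-{[(trifluoromethyl)sulfonyl]oxy}but-2-enoate | COC(=O)/C=C(\C)OS(=O)(=O)C(F)(F)F | intermediate
7 | (2E)-6-(9-borabicyclo[3.3.1]nonan-9-yl)-3-methylhex-2-en-1-ol | OC/C=C(\C)CCCB1C2CCCC1CCC2 | intermediate
8 | methyl (2E,7E)-9-hydroxy-3,7-dimethylnona-2,7-dienoate | COC(=O)/C=C(\C)CCC/C(C)=C/CO | intermediate
9 | methyl (2E)-6-[(2R,3R)-3-(hydroxymethyl)-2-methyloxiran-2-yl]-3-methylhex-2-enoate | COC(=O)/C=C(\C)CCC[C@@]1(C)O[C@@H]1CO | intermediate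
10 | methyl (2E)-6-[(2R,3R)-3-{[(tert-butyldimethylsilyl)oxy]methyl}-2-methyloxiran-2-yl]-3-methylhex-2-enoate | COC(=O)/C=C(\C)CCC[C@@]1(C)O[C@@H]1CO[Si](C)(C)C(C)(C)C | intermediate
11 | methyl (2E,7R)-8-[(tert-butyldimethylsilyl)oxy]-7-formyl-3,7-dimethyloct-2-enoate | COC(=O)/C=C(\C)CCC[C@](C)(CO[Si](C)(C)C(C)(C)C)C=O | intermediate
12 | methyl (2E,7S)-7-{[(tert-butyldimethylsilyl)oxy]methyl}-3,7-dimethylnon-2-en-8-ynoate | COC(=O)/C=C(\C)CCC[C@](C)(CO[Si](C)(C)C(C)(C)C)C#C | intermediate
13 | (E)-1-bromoprop-1-ene | C/C=C/Br | starting material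
14 | methyl (2E,7S,10E)-7-{[(tert-butyldimethylsilyl)oxy]methyl}-3,7-dimethyldodeca-2,10-dien-8-ynoate | COC(=O)/C=C(\C)CCC[C@](C)(CO[Si](C)(C)C(C)(C)C)C#C/C=C/C | intermediate
15 | methyl (2E,7S,10E)-7-{[(tert-butyldimethylsilyl)oxy]methyl}-3,7-dimethyl-9-oxododeca-2,10-dienoate | COC(=O)/C=C(\C)CCC[C@](C)(CO[Si](C)(C)C(C)(C)C)CC(=O)/C=C/C | intermediate
16 | methyl (2E,7S,8Z,10E)-9-[(tert-butyldimethylsilyl)oxy]-7-{[(tert-butyldimethylsilyl)oxy]methyl}-3,7-dimethyldodeca-2,8,10-trienoate | COC(=O)/C=C(\C)CCC[C@](C)(CO[Si](C)(C)C(C)(C)C)/C=C(\O[Si](C)(C)C(C)(C)C)/C=C/C | intermediate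
17 | methyl 6,18-bis[(tert-butyldimethylsilyl)oxy]-12,13,14,15,16-pentanorlabd-6-en-11-oate (trans-fused; C4, C5, C9, C10 as in 28; 8-methyl cis to 10-methyl) | COC(=O)[C@H]1[C@]2(C)CCC[C@](C)(CO[Si](C)(C)C(C)(C)C)[C@H]2C(O[Si](C)(C)C(C)(C)C)=C[C@H]1C | intermediate
18 | 6,18-bis[(tert-butyldimethylsilyl)oxy]-12,13,14,15,16-pentanorlabd-6-en-11-al (configured as 17) | O=C[C@H]1[C@]2(C)CCC[C@](C)(CO[Si](C)(C)C(C)(C)C)[C@H]2C(O[Si](C)(C)C(C)(C)C)=C[C@H]1C | intermediate
19 | 6,18-bis[(tert-butyldimethylsilyl)oxy]-13,14,15,16-tetranorlabda-6,11-diene (configured as 17) | C=C[C@H]1[C@]2(C)CCC[C@](C)(CO[Si](C)(C)C(C)(C)C)[C@H]2C(O[Si](C)(C)C(C)(C)C)=C[C@H]1C | intermediate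
20 | 18-[(tert-butyldimethylsilyl)oxy]-13,14,15,16-tetranorlabda-7,11-dien-6-one (C4, C5, C9, C10 as in 28) | C=C[C@H]1[C@]2(C)CCC[C@](C)(CO[Si](C)(C)C(C)(C)C)[C@H]2C(=O)C=C1C | intermediate
21 | 7,8-epoxy-18-[(tert-butyldimethylsilyl)oxy]-13,14,15,16-tetranorlabd-11-en-6-one (epoxide oxygen on the face opposite the 10-methyl) | C=C[C@H]1[C@]2(C)CCC[C@](C)(CO[Si](C)(C)C(C)(C)C)[C@H]2C(=O)[C@@H]3O[C@]13C | intermediate
22 | 8-hydroxy-18-[(tert-butyldimethylsilyl)oxy]-13,14,15,16-tetranorlabd-11-en-6-one (C4, C5, C8, C9, C10 as in 28) | C=C[C@H]1[C@]2(C)CCC[C@](C)(CO[Si](C)(C)C(C)(C)C)[C@H]2C(=O)C[C@]1(C)O | intermediate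
23 | 18-[(tert-butyldimethylsilyl)oxy]-13,14,15,16-tetranorlabd-11-ene-6,8-diol (all ring stereocentres as in 28) | C=C[C@H]1[C@]2(C)CCC[C@](C)(CO[Si](C)(C)C(C)(C)C)[C@H]2[C@H](O)C[C@]1(C)O | intermediate
24 | 2-chloro-1,3-butadiene | C=CC(Cl)=C | starting material
25 | 12-(9-borabicyclo[3.3.1]nonan-9-yl)-18-[(tert-butyldimethylsilyl)oxy]-13,14,15,16-tetranorlabdane-6,8-diol | C1CCC2CCCC1B2CC[C@H]3[C@]4(C)CCC[C@](C)(CO[Si](C)(C)C(C)(C)C)[C@H]4[C@H](O)C[C@]3(C)O | intermediate
26 | 18-[(tert-butyldimethylsilyl)oxy]labda-13(16),14-diene-6,8-diol (all stereocentres as in 28) | C=CC(=C)CC[C@H]1[C@]2(C)CCC[C@](C)(CO[Si](C)(C)C(C)(C)C)[C@H]2[C@H](O)C[C@]1(C)O | intermediate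
27 | 18-[(tert-butyldimethylsilyl)oxy]-8-hydroxylabda-13(16),14-dien-6-yl acetate | C=CC(=C)CC[C@H]1[C@]2(C)CCC[C@](C)(CO[Si](C)(C)C(C)(C)C)[C@H]2[C@H](OC(C)=O)C[C@]1(C)O | intermediate
28 | (4S,5S,6R,8S,9S,10R)-8,18-dihydroxylabda-13(16),14-dien-6-yl acetate | C=CC(=C)CC[C@H]1[C@]2(C)CCC[C@](C)(CO)[C@H]2[C@H](OC(C)=O)C[C@]1(C)O | target

**Step count.** Total: 18 steps. Longest linear sequence: 17 steps (steps 1 and 3–18); step 2 is a one-step branch.

**Three steps most likely to fail**

Step 10 (key cycloaddition). The dienophile is β,β-disubstituted and the diene terminus sits next to a quaternary carbon, so the cycloaddition may need a temperature at which the dienol ether degrades. The two faces of the dienophile may also be attacked with too little preference with respect to C4.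

Step 14 (epoxidation). Hydroperoxide may add to C8 from the face syn to the 10-methyl, which is the stereoelectronically favoured axial approach, or may not add at all at the hindered β-carbon. Fallback: it sets out from 20. Copper-catalysed conjugate borylation (CuCl, NaOtBu, Xantphos, B2pin2, MeOH, THF) is a syn insertion ruled by steric approach to the open face and should give 8-(4,4,5,5-tetramethyl-1,3,2-dioxaborolan-2-yl)-18-[(tert-butyldimethylsilyl)oxy]-13,14,15,16-tetranorlabd-11-en-6-one F1. Oxidation with NaBO3·4H2O, with retention at C8, gives hydroxy ketone 22, which is isolated here. The fallback comes back to the route at 22, where only the ketone reduction of step 15 remains.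

Step 16 (side-chain coupling). Oxidative addition of the vinyl chloride may be slow, 24 may polymerise, or the hindered alkylborane may be lost by protodeboronation. Fallback: it sets out from 23. Hydroboration with 9-BBN and oxidative work-up (NaOH, H2O2) gives 18-[(tert-butyldimethylsilyl)oxy]-13,14,15,16-tetranorlabdane-6,8,12-triol F2. I2, PPh3 and imidazole convert only the primary alcohol into 12-iodo-18-[(tert-butyldimethylsilyl)oxy]-13,14,15,16-tetranorlabdane-6,8-diol F3. A Li2CuCl4-catalysed coupling with buta-1,3-dien-2-ylmagnesium chloride F4 (from 24 and Mg, used in excess to take up the two hydroxyl protons) then forms C12–C13, and the fallback comes back to the route at 26.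

**Further compounds**

F1 | step 14 | 8-(4,4,5,5-tetramethyl-1,3,2-dioxaborolan-2-yl)-18-[(tert-butyldimethylsilyl)oxy]-13,14,15,16-tetranorlabd-11-en-6-one | C=C[C@H]1[C@]2(C)CCC[C@](C)(CO[Si](C)(C)C(C)(C)C)[C@H]2C(=O)C[C@]1(C)B1OC(C)(C)C(C)(C)O1
F2 | step 16 | 18-[(tert-butyldimethylsilyl)oxy]-13,14,15,16-tetranorlabdane-6,8,12-triol | OCC[C@H]1[C@]2(C)CCC[C@](C)(CO[Si](C)(C)C(C)(C)C)[C@H]2[C@H](O)C[C@]1(C)O
F3 | step 16 | 12-iodo-18-[(tert-butyldimethylsilyl)oxy]-13,14,15,16-tetranorlabdane-6,8-diol | ICC[C@H]1[C@]2(C)CCC[C@](C)(CO[Si](C)(C)C(C)(C)C)[C@H]2[C@H](O)C[C@]1(C)O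
F4 | step 16 | buta-1,3-dien-2-ylmagnesium chloride | C=CC(=C)[Mg]Cl
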